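**Retrosynthetic overview**
1. Target 23 ⇒ acrylic acid 19 + 1-bromopent-1-yne 21: carboxylate-directed vinylic C–H alkynylation, then 5-exo-dig lactonisation, builds the (Z)-butylidene butenolide last.
2. 19 ⇒ ketone 16 (vinyl iodide, hydroxycarbonylation) ⇒ enone lactone 15 by endo-face copper hydride 1,4-reduction, which sets both ring-A methines.
3. 15 ⇒ tricyclic keto acid 14 by oxidative enol–carboxylate lactonisation (bridged γ-lactone, sets C9).
4. 14 ⇒ bromoenone 8 + racemic carbonate 11: one-pot palladium asymmetric allylic alkylation, then 5-exo Heck (cyclopentane, quaternary carbon, ring-B alkene).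
5. 8 ⇒ cyclohexane-1,3-dione + methyl acetoacetate + iodoethane; 11 ⇒ glutaraldehyde. Ring order: rings A and B preformed → cyclopentane → bridging lactone → butenolide.

The route is written for the ligand enantiomer that gives (6R)-12 as drawn.
Locants: tricyclic compounds use fluorene numbering (C4 = ring-A carbonyl carbon, C4b = quaternary carbon, C8a = ring-B methine, C9 = butanoyl-bearing carbon, ring A = C1–C4, ring B = C5–C8); the SMILES strings define the configuration.

**Step 1**
Reactants: 1 cyclohexane-1,3-dione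
Product: 3 2-bromo-3-chlorocyclohex-2-en-1-one, via 2-bromocyclohexane-1,3-dione 2 (not isolated)
Conditions: NBS, CH2Cl2, 0 °C; then (COCl)2, DMF (cat.), 0 °C to rt
Reagents that add atoms: N-bromosuccinimide (O=C1CCC(=O)N1Br); oxalyl chloride (O=C(Cl)C(Cl)=O)
Why: Electrophilic bromination of the enolised 1,3-dione at C2 followed by Vilsmeier-type conversion of the vinylogous acid into the vinylogous acid chloride gives the 2-halo-3-chloroenone, with no stereocentre involved.

**Step 2**
Reactants: 4 methyl 3-oxobutanoate; 5 iodoethane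
Product: 6 methyl 3-oxohexanoate
Conditions: NaH, THF, 0 °C; n-BuLi, 0 °C; then 5, 0 °C to rt; H2O quench
Reagents that add atoms: none
Why: Weiler dianion alkylation, in which the last-formed terminal carbanion of the acetoacetate dianion is ethylated selectively.

**Step 3**
Reactants: 3 2-bromo-3-chlorocyclohex-2-en-1-one; 6 methyl 3-oxohexanoate
Product: 8 2-bromo-3-(2-oxopentyl)cyclohex-2-en-1-one, via keto ester adduct 7 (not isolated)
Conditions: NaH (2.1 equiv), THF, 0 °C to rt; then 6 M HCl, AcOH, 90 °C
Reagents that add atoms: none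
Why: Addition–elimination (vinylogous acyl substitution) of the soft β-keto ester enolate at the chlorine-bearing β-carbon of 3, followed by acidic ester hydrolysis and ketonic decarboxylation, with no stereocentre involved.

**Step 4**
Reactants: 9 pentanedial (glutaraldehyde)
Product: 10 tert-butyl 6-hydroxycyclohex-1-ene-1-carboxylate (racemic)
Conditions: tert-butyl 2-(diethoxyphosphoryl)acetate, K2CO3, H2O, rt
Reagents that add atoms: tert-butyl 2-(diethoxyphosphoryl)acetate (CCOP(=O)(OCC)CC(=O)OC(C)(C)C)
Why: Tandem aldol addition and intramolecular Horner–Wadsworth–Emmons olefination of the dialdehyde closes ring B with the enoate and the allylic hydroxyl in place, and the racemic carbinol centre is of no consequence because it later passes through a symmetric π-allyl.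

**Step 5**
Reactants: 10 tert-butyl 6-hydroxycyclohex-1-ene-1-carboxylate (racemic)
Product: 11 tert-butyl 6-[(methoxycarbonyl)oxy]cyclohex-1-ene-1-carboxylate (racemic)
Conditions: ClCO2Me, pyridine, DMAP (cat.), CH2Cl2, 0 °C
Reagents that add atoms: methyl chloroformate (COC(=O)Cl)
Why: O-acylation of the allylic alcohol gives a methyl carbonate that ionises readily on zerovalent palladium and releases methoxide as the internal base.

**Step 6**
Reactants: 8 2-bromo-3-(2-oxopentyl)cyclohex-2-en-1-one; 11 tert-butyl 6-[(methoxycarbonyl)oxy]cyclohex-1-ene-1-carboxylate (racemic)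
Product: 13 tert-butyl (4bS,8aR)-9-butanoyl-4-oxo-1,2,3,4,7,8,8a,9-octahydro-4bH-fluorene-4b-carboxylate (both C9 epimers), via allylation adduct 12 (not isolated)
Conditions: Pd2(dba)3·CHCl3 (2.5 mol %), DACH-phenyl Trost ligand (7.5 mol %, enantiomer chosen for the C6 configuration of 12), toluene, 0 °C to rt; then Pd(OAc)2 (5 mol %), P(o-tol)3 (12 mol %), 1,2,2,6,6-pentamethylpiperidine, 95 °C
Reagents that add atoms: none
Why: Tsuji–Trost asymmetric allylic alkylation followed by an intramolecular Mizoroki–Heck reaction, in which either enantiomer of 11 gives the same symmetric 2-(alkoxycarbonyl)cyclohexenyl π-allyl palladium, the chiral ligand selects the enantiotopic terminus attacked by the soft vinylogous-diketone carbanion of 8 (sets C8a), and on heating the vinyl bromide adds 5-exo to the α-carbon of the enoate on the only face that gives a cis ring fusion (sets quaternary C4b) with β-hydride elimination away from the quaternary carbon placing the ring-B alkene at C5–C6.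

**Step 7**
Reactants: 13 tert-butyl (4bS,8aR)-9-butanoyl-4-oxo-1,2,3,4,7,8,8a,9-octahydro-4bH-fluorene-4b-carboxylate (both C9 epimers)
Product: 15 (4bS,8aS,9R)-9-butanoyl-9-hydroxy-4-oxo-1,2,3,4,7,8,8a,9-octahydro-4bH-fluorene-4b-carboxylic acid 4b,9-lactone, via carboxylic acid 14 (not isolated)
Conditions: TFA, CH2Cl2, 0 °C to rt, evaporate; then PhI(OAc)2, CH2Cl2–(CF3)2CHOH, 0 °C
Reagents that add atoms: none
Why: Acidolysis of the tert-butyl ester and then oxylactonisation of the keto acid with a hypervalent iodine reagent, in which the enolised vinylogous 1,3-diketone is oxidised at C9 and captured by the carboxylic acid, which can only reach C9 on its own face, so both C9 epimers converge on one bridged 2-oxabicyclo[2.2.1]heptenone and C9 is set.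

**Step 8**
Reactants: 15 (4bS,8aS,9R)-9-butanoyl-9-hydroxy-4-oxo-1,2,3,4,7,8,8a,9-octahydro-4bH-fluorene-4b-carboxylic acid 4b,9-lactone
Product: 16 (4aS,4bS,8aS,9S,9aR)-9-butanoyl-9-hydroxy-4-oxo-1,2,3,4,4a,7,8,8a,9,9a-decahydro-4bH-fluorene-4b-carboxylic acid 4b,9-lactone
Conditions: [(Ph3P)CuH]6 (0.4 equiv), H2O (3 equiv), THF, rt
Reagents that add atoms: none
Why: Copper hydride conjugate reduction of the enone, in which the ring-B CH2 on the one-carbon bridge blocks the exo face as the syn-7 methyl does in camphor, so hydride adds to C9a and the enolate is protonated at C4a from the endo (lactone) face to give the cis, exo-fused ring A while the isolated alkene, the saturated ketone and the lactone are untouched.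

**Step 9**
Reactants: 16 (4aS,4bS,8aS,9S,9aR)-9-butanoyl-9-hydroxy-4-oxo-1,2,3,4,4a,7,8,8a,9,9a-decahydro-4bH-fluorene-4b-carboxylic acid 4b,9-lactone
Product: 18 (4aS,4bS,8aS,9S,9aR)-9-butanoyl-9-hydroxy-4-iodo-1,2,4a,7,8,8a,9,9a-octahydro-4bH-fluorene-4b-carboxylic acid 4b,9-lactone, via hydrazone 17 (not isolated)
Conditions: N2H4·H2O, Et3N, EtOH, rt, evaporate; then I2, 1,1,3,3-tetramethylguanidine, THF, 0 °C
Reagents that add atoms: hydrazine (NN); iodine (II)
Why: Barton vinyl iodide synthesis, in which the ring ketone condenses with hydrazine in preference to the neopentyl-type butanoyl ketone and iodine oxidation of the hydrazone with loss of N2 gives the less substituted vinyl iodide without touching any stereocentre.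

**Step 10**
Reactants: 18 (4aS,4bS,8aS,9S,9aR)-9-butanoyl-9-hydroxy-4-iodo-1,2,4a,7,8,8a,9,9a-octahydro-4bH-fluorene-4b-carboxylic acid 4b,9-lactone
Product: 19 (4aR,4bR,8aS,9S,9aR)-9-butanoyl-9-hydroxy-1,2,4a,7,8,8a,9,9a-octahydro-4bH-fluorene-4,4b-dicarboxylic acid 4b,9-lactone
Conditions: Pd(OAc)2 (5 mol %), dppf, CO (1 atm), H2O, Et3N, DMF, 60 °C
Reagents that add atoms: carbon monoxide ([C-]#[O+]); water (O)
Why: Palladium-catalysed hydroxycarbonylation of the vinyl iodide (oxidative addition, CO insertion, hydrolysis of the acyl palladium) puts the future butenolide carbonyl carbon on C4 with all stereocentres unchanged.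

**Step 11**
Reactants: 20 pent-1-yne
Product: 21 1-bromopent-1-yne
Conditions: NBS, AgNO3 (10 mol %), acetone, rt
Reagents that add atoms: N-bromosuccinimide (O=C1CCC(=O)N1Br)
Why: Silver-catalysed electrophilic bromination of the terminal alkyne via the silver acetylide gives the 1-bromoalkyne.

**Step 12**
Reactants: 19 (4aR,4bR,8aS,9S,9aR)-9-butanoyl-9-hydroxy-1,2,4a,7,8,8a,9,9a-octahydro-4bH-fluorene-4,4b-dicarboxylic acid 4b,9-lactone; 21 1-bromopent-1-yne
Product: 23 CNP0423313.1 (target; Z-butylidene butenolide closed from the C4 carboxyl group onto the C3 alkyne), via enynoic acid 22 (not isolated)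
Conditions: [Cp*RhCl2]2 (2.5 mol %), AgSbF6 (10 mol %), NaOAc (1.2 equiv), ClCH2CH2Cl, 50 °C
Reagents that add atoms: none
Why: Proposed new method: the carboxylate of 19 directs trivalent rhodium to the cis vinylic C3–H bond (five-membered rhodacycle), insertion of the bromoalkyne with rhodium on the propyl-bearing carbon and β-bromide elimination give enynoic acid 22, and the Lewis-acidic rhodium or the monovalent silver present then triggers anti 5-exo-dig oxa-cyclisation to the (Z)-ylidene butenolide with no stereocentre touched; the closest known reactions are the Cp*Rh- and Cp*Ir-catalysed ortho C–H alkynylation of benzoic acids and benzamides with silyl bromoalkynes and the silver-catalysed (Z)-selective lactonisation of 2-en-4-ynoic acids, which have not been shown in one operation for a vinylic acid and an alkyl bromoalkyne.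

**Compound list**
1 | cyclohexane-1,3-dione | O=C1CCCC(=O)C1 | starting material
2 | 2-bromocyclohexane-1,3-dione | O=C1CCCC(=O)C1Br | intermediate
3 | 2-bromo-3-chlorocyclohex-2-en-1-one | O=C1CCCC(Cl)=C1Br | intermediate
4 | methyl 3-oxobutanoate (methyl acetoacetate) | CC(=O)CC(=O)OC | starting material
5 | iodoethane | CCI | starting material
6 | methyl 3-oxohexanoate | CCCC(=O)CC(=O)OC | intermediate
7 | methyl 2-(2-bromo-3-oxocyclohex-1-en-1-yl)-3-oxohexanoate | CCCC(=O)C(C(=O)OC)C1=C(Br)C(=O)CCC1 | intermediate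
8 | 2-bromo-3-(2-oxopentyl)cyclohex-2-en-1-one | CCCC(=O)CC1=C(Br)C(=O)CCC1 | intermediate
9 | pentanedial (glutaraldehyde) | O=CCCCC=O | starting material
10 | tert-butyl 6-hydroxycyclohex-1-ene-1-carboxylate, racemic | OC1CCCC=C1C(=O)OC(C)(C)C | intermediate
11 | tert-butyl 6-[(methoxycarbonyl)oxy]cyclohex-1-ene-1-carboxylate, racemic | COC(=O)OC1CCCC=C1C(=O)OC(C)(C)C | intermediate
12 | tert-butyl (6R)-6-[1-(2-bromo-3-oxocyclohex-1-en-1-yl)-2-oxopentyl]cyclohex-1-ene-1-carboxylate, both epimers at the side-chain CH | O=C1CCCC(=C1Br)C(C(=O)CCC)[C@H]1CCCC=C1C(=O)OC(C)(C)C | intermediate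
13 | tert-butyl (4bS,8aR)-9-butanoyl-4-oxo-1,2,3,4,7,8,8a,9-octahydro-4bH-fluorene-4b-carboxylate, cis-fused at C4b/C8a, both C9 epimers | O=C2CCCC1=C2[C@]2(C(=O)OC(C)(C)C)C=CCC[C@@H]2C1C(=O)CCC | intermediate
14 | (4bS,8aR)-9-butanoyl-4-oxo-1,2,3,4,7,8,8a,9-octahydro-4bH-fluorene-4b-carboxylic acid, both C9 epimers | O=C2CCCC1=C2[C@]2(C(=O)O)C=CCC[C@@H]2C1C(=O)CCC | intermediate
15 | (4bS,8aS,9R)-9-butanoyl-9-hydroxy-4-oxo-1,2,3,4,7,8,8a,9-octahydro-4bH-fluorene-4b-carboxylic acid 4b,9-lactone | O=C2CCCC1=C2[C@]23C=CCC[C@@H]2[C@@]1(C(=O)CCC)OC3=O | intermediate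
16 | (4aS,4bS,8aS,9S,9aR)-9-butanoyl-9-hydroxy-4-oxo-1,2,3,4,4a,7,8,8a,9,9a-decahydro-4bH-fluorene-4b-carboxylic acid 4b,9-lactone (H-4a and H-9a on the lactone face) | O=C2CCC[C@@H]1[C@H]2[C@]23C=CCC[C@@H]2[C@@]1(C(=O)CCC)OC3=O | intermediate
17 | (4aS,4bR,8aS,9S,9aR)-9-butanoyl-4-hydrazinylidene-9-hydroxy-1,2,3,4,4a,7,8,8a,9,9a-decahydro-4bH-fluorene-4b-carboxylic acid 4b,9-lactone | NN=C2CCC[C@@H]1[C@H]2[C@]23C=CCC[C@@H]2[C@@]1(C(=O)CCC)OC3=O | intermediate
18 | (4aS,4bS,8aS,9S,9aR)-9-butanoyl-9-hydroxy-4-iodo-1,2,4a,7,8,8a,9,9a-octahydro-4bH-fluorene-4b-carboxylic acid 4b,9-lactone | IC2=CCC[C@@H]1[C@H]2[C@]23C=CCC[C@@H]2[C@@]1(C(=O)CCC)OC3=O | intermediate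
19 | (4aR,4bR,8aS,9S,9aR)-9-butanoyl-9-hydroxy-1,2,4a,7,8,8a,9,9a-octahydro-4bH-fluorene-4,4b-dicarboxylic acid 4b,9-lactone | OC(=O)C2=CCC[C@@H]1[C@H]2[C@]23C=CCC[C@@H]2[C@@]1(C(=O)CCC)OC3=O | intermediate
20 | pent-1-yne | CCCC#C | starting material
21 | 1-bromopent-1-yne | CCCC#CBr | intermediate
22 | (4aS,4bR,8aS,9S,9aR)-9-butanoyl-9-hydroxy-3-(pent-1-yn-1-yl)-1,2,4a,7,8,8a,9,9a-octahydro-4bH-fluorene-4,4b-dicarboxylic acid 4b,9-lactone | OC(=O)C2=C(C#CCCC)CC[C@@H]1[C@H]2[C@]23C=CCC[C@@H]2[C@@]1(C(=O)CCC)OC3=O | intermediate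
23 | CNP0423313.1: (4aS,4bR,8aS,9S,9aR) dilactone of 22 in which the C4 carboxyl group is closed onto the alkyne as a (Z)-butylidene butenolide fused at C3–C4 | CCC/C=C1\OC(=O)C2=C1CC[C@@H]1[C@H]2[C@]23C=CCC[C@@H]2[C@@]1(C(=O)CCC)OC3=O | target

**Totals**
Total step count: 12 (three branches: steps 1–3, steps 4–5, step 11).
Longest linear sequence: 8 steps (1, 3, 6, 7, 8, 9, 10, 12).

**Three steps most likely to fail**

Step 12 (the proposed new step). The risks are slow vinylic C–H rhodation next to the crowded C4a centre, loss of the bromoalkyne by homocoupling, and 6-endo closure to a pyranone. The fallback uses known chemistry, sets out from 16 and comes back at 23. Stork enamine acylation of 16 (pyrrolidine, TsOH cat., benzene, reflux; pentanoyl chloride, Et3N; aqueous AcOH) gives the 3-pentanoyl ketone F1, the cyclohexanone forming its enamine far faster than the hindered butanoyl ketone. NaH and PhNTf2 convert the enolised β-diketone into the ring enol triflate F2. Pd(OAc)2/dppp under CO (1 atm) with Et3N in DMF at 60 °C then gives an acyl palladium that is trapped by the enol oxygen of the pentanoyl ketone, the carbonylative enol-lactonisation known for 3-alkylidenephthalides, to give 23.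

Step 6. The risks are insertion of zerovalent palladium into the C–Br bond before allylation, reversible allylation at 95 °C eroding the C8a configuration, and interference of the acidic C9–H in the Heck stage. The fallback sets out from 7 (isolated after the first stage of step 3) and 11 and comes back at 14. The fully substituted β-keto ester 7 is allylated under the same Trost conditions (ligand enantiomer as required) to the quaternary allylation adduct F3, which has no acidic C–H. A separate Heck cyclisation (Pd(OAc)2, P(o-tol)3, pentamethylpiperidine, 95 °C) gives the tricyclic diester F4. TFA and then 6 M HCl–AcOH at 80 °C remove the tert-butyl group and the methoxycarbonyl group (hydrolysis and decarboxylation) to give 14, which continues with the PhI(OAc)2 stage of step 7.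

Step 7. The risks are acetoxylation or oxidation at another enolisable site instead of lactonisation, and strain in the bridged lactone. The fallback sets out from 13 and comes back at 15. After TFA as before, NBS (CH2Cl2, 0 °C) brominates the vinylogous diketone at C9 to the tertiary allylic bromide F5. AgOTf with 2,6-lutidine then ionises it, and the carboxylic acid on the same face captures the cation, replacing the hypervalent-iodine oxidation by halogenation and silver-assisted lactonisation.

**Further compounds**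
F1 | step 12 | (4aS,4bS,8aS,9S,9aR)-9-butanoyl-9-hydroxy-4-oxo-3-pentanoyl-1,2,3,4,4a,7,8,8a,9,9a-decahydro-4bH-fluorene-4b-carboxylic acid 4b,9-lactone (enolised, C3 unassigned) | O=C2C(C(=O)CCCC)CC[C@@H]1[C@H]2[C@]23C=CCC[C@@H]2[C@@]1(C(=O)CCC)OC3=O
F2 | step 12 | (4aS,4bS,8aS,9S,9aR)-9-butanoyl-9-hydroxy-3-pentanoyl-4-(trifluoromethanesulfonyloxy)-1,2,4a,7,8,8a,9,9a-octahydro-4bH-fluorene-4b-carboxylic acid 4b,9-lactone | FC(F)(F)S(=O)(=O)OC2=C(C(=O)CCCC)CC[C@@H]1[C@H]2[C@]23C=CCC[C@@H]2[C@@]1(C(=O)CCC)OC3=O
F3 | step 6 | tert-butyl (6S)-6-[1-(2-bromo-3-oxocyclohex-1-en-1-yl)-1-(methoxycarbonyl)-2-oxopentyl]cyclohex-1-ene-1-carboxylate (same spatial arrangement at C6 as 12, both epimers at the quaternary side-chain carbon) | O=C1CCCC(=C1Br)C(C(=O)OC)(C(=O)CCC)[C@H]1CCCC=C1C(=O)OC(C)(C)C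
F4 | step 6 | 4b-tert-butyl 9-methyl (4bS,8aS)-9-butanoyl-4-oxo-1,2,3,4,7,8,8a,9-octahydro-4bH-fluorene-4b,9-dicarboxylate (both C9 epimers) | O=C2CCCC1=C2[C@]2(C(=O)OC(C)(C)C)C=CCC[C@@H]2C1(C(=O)OC)C(=O)CCC
F5 | step 7 | (4bS,8aS)-9-bromo-9-butanoyl-4-oxo-1,2,3,4,7,8,8a,9-octahydro-4bH-fluorene-4b-carboxylic acid (both C9 epimers) | O=C2CCCC1=C2[C@]2(C(=O)O)C=CCC[C@@H]2C1(Br)C(=O)CCC
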